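**Retrosynthetic overview**

1. Target ⇒ C4–prenyl bond: last-step C-alkylation of the only ring CH of a 6,6-diprenyl-2-acyl dienone.
2. That dienone ⇒ ring C1–C2 bond: intramolecular Claisen condensation of the acyclic methyl 2,2-diprenyl-3,5,7-trioxo-9-phenylnonanoate. This closes the only ring made in the route; the phenyl ring is bought.
3. Triketo ester ⇒ chain C3–C4 bond: acid chloride of monomethyl diprenylmalonate plus the terminal carbanion of the 6-phenylhexane-2,4-dione dianion.
4. Fragments ⇒ dimethyl malonate + 2 prenyl bromide; acetylacetone + benzyl bromide.
5. Feature used: in the six-membered carbocycle the C1 ketone lies between the quaternary gem-diprenyl C6 and the acyl-bearing C2, and C2 is the mid-carbon of a 1,3-diketone (C3–O and the exocyclic acyl C=O). C1–C2 is therefore the bond between an ester carbon on C6 and a diketone carbanion.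

Key step: step 6

Remark: 12, 13 and 14 are sets of rapidly interconverting keto–enol tautomers; 12 is written as the triketone, 13 and 14 as the 3,5-dihydroxy-dienone form of the target SMILES. Ring numbering is C1 (ketone), C2 (acyl), C3, C4, C5, C6 (gem-diprenyl). Only lithium dianions pre-formed with LiN(i-Pr)2 are numbered as intermediates; other enolates are treated as the ionised form of the numbered compound.

**Route**

Step 1
Reactants: 1 dimethyl malonate; 2 prenyl bromide (1-bromo-3-methylbut-2-ene)
Product: 4 dimethyl 2,2-bis(3-methylbut-2-enyl)malonate, via dimethyl 2-(3-methylbut-2-enyl)malonate 3 (not isolated)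
Conditions: NaH (2.3 equiv), 2 (2.3 equiv), THF/DMF, 0 °C to rt
Reagents that add atoms: none
Why: Malonic ester alkylation, in which the malonate enolate displaces bromide from the primary allylic carbon of 2 (SN2) and the enolate of 3 formed under the same conditions does so a second time.

Step 2
Reactants: 4 dimethyl 2,2-bis(3-methylbut-2-enyl)malonate
Product: 5 2-(methoxycarbonyl)-5-methyl-2-(3-methylbut-2-enyl)hex-4-enoic acid (monomethyl 2,2-diprenylmalonate)
Conditions: KOH (1.1 equiv), MeOH/H2O, rt to 40 °C; then 1 M HCl to pH 3, 0 °C
Reagents that add atoms: potassium hydroxide, [K+].[OH-]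
Why: Mono-saponification of a disubstituted malonate, which should stop at the half ester because the carboxylate formed first repels hydroxide from the neighbouring hindered ester; brief cold acidification avoids lactonisation onto a prenyl group and decarboxylation.

Step 3
Reactants: 5 2-(methoxycarbonyl)-5-methyl-2-(3-methylbut-2-enyl)hex-4-enoic acid
Product: 6 methyl 2-(chlorocarbonyl)-5-methyl-2-(3-methylbut-2-enyl)hex-4-enoate
Conditions: 1-chloro-N,N,2-trimethylprop-1-en-1-amine (1.2 equiv), CH2Cl2, 0 °C to rt; volatiles removed, used crude
Reagents that add atoms: 1-chloro-N,N,2-trimethylprop-1-en-1-amine, CC(C)=C(Cl)N(C)C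
Why: Acid chloride formation with an α-chloroenamine proceeds through an acyloxyiminium chloride under neutral conditions, so no HCl is released that could add to the prenyl double bonds or induce lactonisation; the amide by-product is inert in step 5.

Step 4
Reactants: 7 acetylacetone (pentane-2,4-dione); 8 benzyl bromide
Product: 10 6-phenylhexane-2,4-dione, via dilithium dianion of acetylacetone 9 (not isolated)
Conditions: LiN(i-Pr)2 (2.1 equiv), THF, −78 to 0 °C; then 8 (0.95 equiv), 0 °C; 1 M HCl work-up
Reagents that add atoms: none
Why: Terminal (γ) alkylation of a β-diketone dianion, in which the localised methyl carbanion of 9 is far more nucleophilic than the delocalised central carbon, so benzylation (SN2) should occur only at the terminus.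

Step 5
Reactants: 10 6-phenylhexane-2,4-dione; 6 methyl 2-(chlorocarbonyl)-5-methyl-2-(3-methylbut-2-enyl)hex-4-enoate
Product: 12 methyl 2,2-bis(3-methylbut-2-enyl)-3,5,7-trioxo-9-phenylnonanoate, via dilithium dianion of 6-phenylhexane-2,4-dione 11 (not isolated)
Conditions: 10 (2.2 equiv), LiN(i-Pr)2 (4.5 equiv), THF, −78 to 0 °C; then 6 (1.0 equiv) in THF added slowly, −78 °C; cold 1 M HCl to pH 4; used promptly
Reagents that add atoms: none
Why: C-Acylation of a β-diketone dianion at its terminal carbon, where LiN(i-Pr)2 removes the second proton kinetically from the C1 methyl of 10 in preference to the C5 methylene, the resulting carbanion attacks the acid chloride much faster than the methyl ester, and the excess dianion takes up the proton of the more acidic triketone product.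

Step 6
Reactants: 12 methyl 2,2-bis(3-methylbut-2-enyl)-3,5,7-trioxo-9-phenylnonanoate
Product: 13 3,5-dihydroxy-6,6-bis(3-methylbut-2-enyl)-2-(3-phenylpropanoyl)cyclohexa-2,4-dien-1-one
Conditions: Mg(OMe)2 (4 equiv), MeOH, reflux; then cold 1 M HCl to pH 2–3, EtOAc extraction
Reagents that add atoms: none
Why: Mg(OMe)2 should convert 12 into a magnesium-chelated polyenolate in which both doubly activated methylenes (chain C4 and C6) are ionised; chain C6, the carbon between the C5 and C7 carbonyls, adds to the ester carbonyl (chain C1) and methoxide leaves the tetrahedral intermediate, forming ring bond C1–C2. This is the intramolecular Claisen (Dieckmann-type) condensation by which 3,5,7-triketo esters are converted into acylphloroglucinols. The six-membered carbocycle closes in a 6-exo-trig mode, the nucleophilic carbon attacking a carbonyl whose C=O bond lies outside the forming ring. No stereocentre is created, since ring C6 carries two identical prenyl groups and every other ring carbon is sp2. The step needs C- over O-acylation and Claisen over aldol closure: the only oxygen that can reach the ester through a six-membered transition state is the C5 enolate oxygen, the enol lactone it would give is reopened by methoxide, the carbocyclic product leaves the equilibrium as its strongly stabilised tricarbonyl enolate, and magnesium chelation of the 1,3-dioxygen units keeps the enolate oxygens occupied. The quaternary chain C2 cannot enolise, which keeps the ester electrophilic, rules out the resorcylate-type aldol and prevents aromatisation, while the one remaining aldol (chain C8 onto the hindered, enolate-bound C3 carbonyl) would need a proton far less acidic than methoxide can remove.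

Step 7
Reactants: 13 3,5-dihydroxy-6,6-bis(3-methylbut-2-enyl)-2-(3-phenylpropanoyl)cyclohexa-2,4-dien-1-one; 2 prenyl bromide
Product: 14 helilupolone, 3,5-dihydroxy-4,6,6-tris(3-methylbut-2-enyl)-2-(3-phenylpropanoyl)cyclohexa-2,4-dien-1-one
Conditions: KOH (2.0 equiv), H2O/MeOH, 0 °C, argon; 2 (1.05 equiv) added dropwise, 0 °C; then cold 1 M HCl
Reagents that add atoms: none
Why: C-Alkylation of a vinylogous acid enolate, in which the dianion of 13 should attack the primary allylic bromide through ring C4, the only ring carbon still bearing hydrogen and the mid-carbon of the C3/C5 dioxygenated unit, while the protic medium solvates the enolate oxygens and disfavours O-alkylation, as in the conversion of deoxyhumulone-type hop acids into lupulones.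

**Compound list**

1 | dimethyl malonate | COC(=O)CC(=O)OC | starting material
2 | prenyl bromide (1-bromo-3-methylbut-2-ene) | CC(C)=CCBr | starting material
3 | dimethyl 2-(3-methylbut-2-enyl)malonate (formed in situ) | COC(=O)C(CC=C(C)C)C(=O)OC | intermediate
4 | dimethyl 2,2-bis(3-methylbut-2-enyl)malonate | COC(=O)C(CC=C(C)C)(CC=C(C)C)C(=O)OC | intermediate
5 | 2-(methoxycarbonyl)-5-methyl-2-(3-methylbut-2-enyl)hex-4-enoic acid | COC(=O)C(CC=C(C)C)(CC=C(C)C)C(=O)O | intermediate
6 | methyl 2-(chlorocarbonyl)-5-methyl-2-(3-methylbut-2-enyl)hex-4-enoate | COC(=O)C(CC=C(C)C)(CC=C(C)C)C(=O)Cl | intermediate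
7 | acetylacetone (pentane-2,4-dione) | CC(=O)CC(C)=O | starting material
8 | benzyl bromide | BrCc1ccccc1 | starting material
9 | dilithium dianion of acetylacetone (formed in situ) | C=C([O-])C=C(C)[O-].[Li+].[Li+] | intermediate
10 | 6-phenylhexane-2,4-dione | CC(=O)CC(=O)CCc1ccccc1 | intermediate
11 | dilithium dianion of 6-phenylhexane-2,4-dione (formed in situ) | C=C([O-])C=C([O-])CCc1ccccc1.[Li+].[Li+] | intermediate
12 | methyl 2,2-bis(3-methylbut-2-enyl)-3,5,7-trioxo-9-phenylnonanoate | COC(=O)C(CC=C(C)C)(CC=C(C)C)C(=O)CC(=O)CC(=O)CCc1ccccc1 | intermediate
13 | 3,5-dihydroxy-6,6-bis(3-methylbut-2-enyl)-2-(3-phenylpropanoyl)cyclohexa-2,4-dien-1-one | O=C1C(C(=O)CCc2ccccc2)=C(O)C=C(O)C1(CC=C(C)C)CC=C(C)C | intermediate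
14 | helilupolone | CC(C)=CCC1=C(O)C(CC=C(C)C)(CC=C(C)C)C(=O)C(C(=O)CCc2ccccc2)=C1O | target

**Step count**

Total steps: 7. Longest linear sequence: 6 steps (steps 1, 2, 3, 5, 6, 7 from dimethyl malonate); the diketone branch contributes step 4.

**Steps most likely to fail**

1. Step 6 (key Claisen closure). The polyenolate may close through the C5 enolate oxygen to the enol lactone faster than that lactone is reopened. Alternatively, methoxide may cleave the chain by retro-Claisen attack at the ketone beside the quaternary carbon, so that the carbocycle does not accumulate. Fallback: the ring is taken from an aromatic precursor instead of being closed, setting out from prenyl bromide 2 and returning at target 14. Friedel–Crafts acylation of commercial phloroglucinol with 3-phenylpropanoyl chloride (AlCl3, nitrobenzene, 60 °C) should give 1-(2,4,6-trihydroxyphenyl)-3-phenylpropan-1-one F1. Exhaustive dearomatising C-prenylation of F1 with 2 (3.1 equiv, NaOMe, MeOH, 0 °C), the classical entry to lupulone-type triprenyl compounds, should then give 14 directly, at the price of a demanding separation from under- and over-alkylated material.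

2. Step 5 (dianion acylation). Proton transfer from the acidic triketone product may quench the dianion, the product enolate may be acylated a second time, or the hindered acid chloride may react too slowly to compete with these processes. Fallback: the acylation is replaced by an aldol addition followed by oxidation, setting out from acid chloride 6 and dianion 11 and returning at 12. Reduction of 6 with LiAlH(O-t-Bu)3 (THF, −78 °C) should give the non-enolisable aldehyde methyl 2-formyl-5-methyl-2-(3-methylbut-2-enyl)hex-4-enoate F2. Addition of 11 (1.1 equiv, THF, −78 °C) through its terminal carbon should give racemic methyl 3-hydroxy-2,2-bis(3-methylbut-2-enyl)-5,7-dioxo-9-phenylnonanoate F3, whose alkoxide neither quenches the dianion nor accepts a second electrophile. Dess–Martin oxidation of the carbinol (CH2Cl2, NaHCO3, 0 °C), which removes the only stereocentre, should then give 12.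

3. Step 7 (C4 prenylation). Alkylation may occur on an enol oxygen instead of on C4, a second prenyl group may enter at C4, and the electron-rich enolate may oxidise in air. Fallback: Tsuji–Trost allylation from 13 to 14 with methyl 3-methylbut-2-enyl carbonate and Pd(PPh3)4 (zerovalent palladium, 5 mol %) in THF at rt without added base. The methoxide released on ionisation deprotonates 13, and the soft carbon nucleophile should attack the unsubstituted terminus of the 1,1-dimethylallyl palladium intermediate to place a linear prenyl group on C4. Any O-allyl enol ether is re-ionised by the catalyst and funnelled to the C-allylated product. This fallback makes no compound outside the list (F0).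

**Further compounds**

F1 | step 6 | 1-(2,4,6-trihydroxyphenyl)-3-phenylpropan-1-one | O=C(CCc1ccccc1)c1c(O)cc(O)cc1O
F2 | step 5 | methyl 2-formyl-5-methyl-2-(3-methylbut-2-enyl)hex-4-enoate | COC(=O)C(CC=C(C)C)(CC=C(C)C)C=O
F3 | step 5 | methyl 3-hydroxy-2,2-bis(3-methylbut-2-enyl)-5,7-dioxo-9-phenylnonanoate (racemic) | COC(=O)C(CC=C(C)C)(CC=C(C)C)C(O)CC(=O)CC(=O)CCc1ccccc1
F0 | step 7 | none | none
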